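**Plan**

- Rings: A is the central coumarin (C2–C8a), B the primed coumarin bound through C8' to C6, C the doubly primed coumarin bound through C3'' to O7.
- Cuts, latest first: ring C at C3''=C4'' and O1''–C2'' (Perkin-type condensation) and at C3''–O7 (phenol alkylation); the pyranones of rings A and B together at C3=C4, C3'=C4' and both lactone C–O bonds (double Wittig lactonisation); C4–C4a of ring A (formylation); the benzene of ring B at C8a'–C4a' and C6'–C5' (Diels–Alder).
- Enabling feature: ring B carries ring A on C8', flanked by the oxygenated carbons C7' and C8a', has the one-carbon branch C4' on C4a' and plain CH at C5' and C6'. This is a 3-aryl-2,4-dihydroxybenzoate, which maps onto a 2-aryl-1,3-dioxygenated butadiene (C8a', C8', C7', C6') and a propiolate (C5', C4a', C4').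
- Forward: the ring A benzene is bought as an arylacetic acid whose benzylic carbon becomes C8', so the C6–C8' bond exists before ring B does; then the ring B benzene (step 6), both pyranones at once (step 12), ring C (step 15) and O-demethylation (step 16).
- Stereochemistry: the target has no stereocentre; the ketal centre of the cycloadduct and the diene geometry are erased on aromatisation.

Key step: step 6

Remark: the structure specifies no configuration for the hindered C6–C8' axis, so it is left uncontrolled; all chiral intermediates are racemic.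

**Route**

Step 1
Reactants: 1 (2,4-dihydroxyphenyl)acetic acid
Product: 2 methyl (2,4-dihydroxyphenyl)acetate
Conditions: MeOH, cat. H2SO4, reflux
Reagents that add atoms: methanol, CO
Why: Fischer esterification in excess methanol should give the methyl ester and also open any benzofuranone lactone formed from the ortho-hydroxyl.

Step 2
Reactants: 2 methyl (2,4-dihydroxyphenyl)acetate
Product: 3 methyl [2,4-bis(benzyloxy)phenyl]acetate
Conditions: BnBr (2.2 equiv), K2CO3, DMF, 50 °C
Reagents that add atoms: benzyl bromide, BrCc1ccccc1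
Why: Williamson etherification should benzylate both phenoxides, while the arylacetate CH2 is not acidic enough to be alkylated by K2CO3.

Step 3
Reactants: 3 methyl [2,4-bis(benzyloxy)phenyl]acetate; 4 acetyl chloride
Product: 5 methyl 2-[2,4-bis(benzyloxy)phenyl]-3-oxobutanoate (racemic)
Conditions: LiN(SiMe3)2 (2.1 equiv), THF, −78 °C; enolate added to 4, −78 → 0 °C; aq. NH4Cl
Reagents that add atoms: none
Why: Claisen-type C-acylation of the lithium ester enolate by acetyl chloride should give the β-keto ester, which the second equivalent of base converts at once into its stabilised enolate so that no second acylation occurs.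

Step 4
Reactants: 5 methyl 2-[2,4-bis(benzyloxy)phenyl]-3-oxobutanoate
Product: 6 methyl 2-[2,4-bis(benzyloxy)phenyl]-3-(trimethylsilyloxy)but-2-enoate (E/Z not controlled)
Conditions: Me3SiCl, Et3N, PhMe, rt; filtered under argon, concentrated
Reagents that add atoms: chlorotrimethylsilane, C[Si](C)(C)Cl
Why: Soft enolisation of the strongly enolised α-aryl β-keto ester with Et3N and O-silylation by Me3SiCl, the first stage of the Chan diene preparation, should give the silyl enol ether.

Step 5
Reactants: 6 methyl 2-[2,4-bis(benzyloxy)phenyl]-3-(trimethylsilyloxy)but-2-enoate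
Product: 7 2-[2,4-bis(benzyloxy)phenyl]-1-methoxy-1,3-bis(trimethylsilyloxy)buta-1,3-diene (ketene acetal geometry not controlled)
Conditions: LiN(iPr)2, THF, −78 °C; Me3SiCl, −78 °C → rt; pentane, filtered, concentrated, used crude
Reagents that add atoms: chlorotrimethylsilane, C[Si](C)(C)Cl
Why: Kinetic γ-deprotonation of the vinylogous ester by LiN(iPr)2 and O-silylation of the dienolate (Chan–Brassard diene synthesis) should give the moisture-sensitive cross-conjugated ketene acetal.

Step 6
Reactants: 7 2-[2,4-bis(benzyloxy)phenyl]-1-methoxy-1,3-bis(trimethylsilyloxy)buta-1,3-diene; 8 methyl propiolate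
Product: 11 methyl 3-[2,4-bis(benzyloxy)phenyl]-2,4-dihydroxybenzoate, via ketal cycloadduct 9 (not isolated), via aryl bis(trimethylsilyl) ether 10 (not isolated)
Conditions: 8 (3 equiv), PhMe, 90 °C, sealed tube; then 1 M HCl, THF, rt
Reagents that add atoms: none
Why: The HOMO-raised diene 7 should add to the alkynoate in a concerted but strongly asynchronous [4+2] cycloaddition, whose ionic limit is attack of the CH2 terminus on the β-carbon followed by collapse of the α-carbon onto the oxygen-stabilised ketene acetal carbon, so that C6'–C5' and C8a'–C4a' are formed. The closest known reaction type is the Diels–Alder reaction and aromatisation of 1-alkoxy-1,3-bis(silyloxy)butadienes (Chan- or Brassard-type dienes) with acetylenic esters, which gives 2,4-dihydroxybenzoates. The carbocycle of ring B is closed intermolecularly in the [4+2] mode, and ketal 9 then aromatises by 1,4-elimination of methanol to 10, whose two silyl ethers are hydrolysed in the acidic work-up. The only stereocentre formed, the ketal carbon of 9, disappears on aromatisation, so neither it nor the ketene acetal geometry of 7 needs control. Regioselectivity is the one selectivity required and is secured by the polarity of the partners: the largest HOMO coefficient of 7 lies on the CH2 terminus and the largest LUMO coefficient of 8 on its β-carbon, which places the ester next to the carbon that becomes C8a'. The aryl group on the internal diene carbon disfavours the s-trans rotamer and so predisposes 7 to the reactive s-cis form.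

Step 7
Reactants: 11 methyl 3-[2,4-bis(benzyloxy)phenyl]-2,4-dihydroxybenzoate
Product: 12 methyl 3-[2,4-bis(benzyloxy)phenyl]-2-hydroxy-4-methoxybenzoate
Conditions: MeI (1.1 equiv), K2CO3, acetone, reflux
Reagents that add atoms: iodomethane, CI
Why: Williamson methylation should be selective for the 4-hydroxyl because the 2-hydroxyl is held in a hydrogen bond to the ester carbonyl and is the weaker nucleophile.

Step 8
Reactants: 12 methyl 3-[2,4-bis(benzyloxy)phenyl]-2-hydroxy-4-methoxybenzoate
Product: 13 2-[2,4-bis(benzyloxy)phenyl]-6-(hydroxymethyl)-3-methoxyphenol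
Conditions: LiAlH4, THF, 0 °C → rt; H2O, aq. NH4Cl to about pH 6; used directly
Reagents that add atoms: none
Why: Hydride reduction of the ester by LiAlH4 should give the salicyl alcohol, with benzyl and methyl ethers inert and the low temperature and near-neutral work-up avoiding benzylic C–O cleavage through a quinone methide.

Step 9
Reactants: 13 2-[2,4-bis(benzyloxy)phenyl]-6-(hydroxymethyl)-3-methoxyphenol
Product: 14 3-[2,4-bis(benzyloxy)phenyl]-2-hydroxy-4-methoxybenzaldehyde
Conditions: activated MnO2 (10 equiv), CH2Cl2, rt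
Reagents that add atoms: none
Why: MnO2 oxidises benzylic alcohols selectively to aldehydes and leaves the free phenol untouched, so the hydrogen-bonded salicylaldehyde should form without over-oxidation.

Step 10
Reactants: 14 3-[2,4-bis(benzyloxy)phenyl]-2-hydroxy-4-methoxybenzaldehyde
Product: 15 3-(2,4-dihydroxyphenyl)-2-hydroxy-4-methoxybenzaldehyde
Conditions: BCl3 (5 equiv), pentamethylbenzene (6 equiv), CH2Cl2, −78 °C; then H2O
Reagents that add atoms: none
Why: Lewis-acid debenzylation with BCl3 in the presence of pentamethylbenzene as a cation scavenger should cleave both aryl benzyl ethers at −78 °C without touching the methyl ether or the aldehyde and without C-benzylating the electron-rich rings.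

Step 11
Reactants: 15 3-(2,4-dihydroxyphenyl)-2-hydroxy-4-methoxybenzaldehyde
Product: 16 5-(3-formyl-2-hydroxy-6-methoxyphenyl)-2,4-dihydroxybenzaldehyde
Conditions: POCl3 (1.2 equiv), DMF (1.5 equiv), MeCN, −15 °C → rt; then H2O, 50 °C
Reagents that add atoms: N,N-dimethylformamide, CN(C)C=O; water, O
Why: Vilsmeier–Haack formylation should occur at the most electron-rich and least hindered carbon, the ring A position para to the hydroxyl next to the biaryl bond and ortho to the other hydroxyl (as resorcinol itself reacts), while ring B is deactivated by its own formyl group.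

Step 12
Reactants: 16 5-(3-formyl-2-hydroxy-6-methoxyphenyl)-2,4-dihydroxybenzaldehyde; 17 ethyl (triphenylphosphoranylidene)acetate
Product: 19 7-hydroxy-6-(7-methoxy-2-oxo-2H-chromen-8-yl)-2H-chromen-2-one, via bis(hydroxycinnamate) diester 18 (not isolated)
Conditions: 17 (2.5 equiv), PhNEt2, reflux (ca. 215 °C)
Reagents that add atoms: none
Why: Double Wittig olefination by the stabilised ylide followed, at this temperature, by E/Z isomerisation of the 2-hydroxycinnamates and 6-exo-trig lactonisation onto the ortho-phenols should close the pyranones of rings B and A in one operation, leaving the ring A hydroxyl para to C4a free as O7.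

Step 13
Reactants: 19 7-hydroxy-6-(7-methoxy-2-oxo-2H-chromen-8-yl)-2H-chromen-2-one; 20 tert-butyl bromoacetate
Product: 21 tert-butyl {[6-(7-methoxy-2-oxo-2H-chromen-8-yl)-2-oxo-2H-chromen-7-yl]oxy}acetate
Conditions: K2CO3, DMF, rt → 50 °C
Reagents that add atoms: none
Why: Williamson alkylation of the only free phenol by the reactive α-bromo ester should proceed under anhydrous carbonate conditions that do not open the lactones.

Step 14
Reactants: 21 tert-butyl {[6-(7-methoxy-2-oxo-2H-chromen-8-yl)-2-oxo-2H-chromen-7-yl]oxy}acetate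
Product: 22 {[6-(7-methoxy-2-oxo-2H-chromen-8-yl)-2-oxo-2H-chromen-7-yl]oxy}acetic acid
Conditions: CF3CO2H, CH2Cl2, rt
Reagents that add atoms: none
Why: Acidolysis of the tert-butyl ester with loss of isobutene should free the aryloxyacetic acid without any base that could open the coumarin lactones.

Step 15
Reactants: 22 {[6-(7-methoxy-2-oxo-2H-chromen-8-yl)-2-oxo-2H-chromen-7-yl]oxy}acetic acid; 23 2-hydroxy-4-methoxybenzaldehyde
Product: 24 7-methoxy-3-{[6-(7-methoxy-2-oxo-2H-chromen-8-yl)-2-oxo-2H-chromen-7-yl]oxy}-2H-chromen-2-one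
Conditions: Ac2O, Et3N, 120 °C
Reagents that add atoms: none
Why: Perkin–Oglialoro condensation, in which the mixed anhydride of the aryloxyacetic acid is enolised, adds to the aldehyde, dehydrates and lactonises onto the phenol, is the established way to 3-aryloxycoumarins and should close ring C with C3'' already bound to O7.

Step 16
Reactants: 24 7-methoxy-3-{[6-(7-methoxy-2-oxo-2H-chromen-8-yl)-2-oxo-2H-chromen-7-yl]oxy}-2H-chromen-2-one
Product: 25 7-hydroxy-3-{[6-(7-hydroxy-2-oxo-2H-chromen-8-yl)-2-oxo-2H-chromen-7-yl]oxy}-2H-chromen-2-one (CNP0215289.0)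
Conditions: BBr3 (8 equiv), CH2Cl2, −78 °C → rt; then H2O
Reagents that add atoms: none
Why: Lewis-acid O-demethylation by BBr3 proceeds by bromide attack on the methyl carbon of the boron-complexed ether, so both aryl methyl ethers should be cleaved while the aryl vinyl ether at C3''–O7 and the three lactones survive.

**Compound list**

1 | (2,4-dihydroxyphenyl)acetic acid | O=C(O)Cc1ccc(O)cc1O | starting material
2 | methyl (2,4-dihydroxyphenyl)acetate | COC(=O)Cc1ccc(O)cc1O | intermediate
3 | methyl [2,4-bis(benzyloxy)phenyl]acetate | COC(=O)Cc1ccc(OCc2ccccc2)cc1OCc1ccccc1 | intermediate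
4 | acetyl chloride | CC(Cl)=O | starting material
5 | methyl 2-[2,4-bis(benzyloxy)phenyl]-3-oxobutanoate (racemic) | COC(=O)C(C(C)=O)c1ccc(OCc2ccccc2)cc1OCc1ccccc1 | intermediate
6 | methyl 2-[2,4-bis(benzyloxy)phenyl]-3-(trimethylsilyloxy)but-2-enoate (E/Z not controlled) | COC(=O)C(=C(C)O[Si](C)(C)C)c1ccc(OCc2ccccc2)cc1OCc1ccccc1 | intermediate
7 | 2-[2,4-bis(benzyloxy)phenyl]-1-methoxy-1,3-bis(trimethylsilyloxy)buta-1,3-diene (ketene acetal geometry not controlled) | COC(O[Si](C)(C)C)=C(c1ccc(OCc2ccccc2)cc1OCc1ccccc1)C(=C)O[Si](C)(C)C | intermediate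
8 | methyl propiolate | C#CC(=O)OC | starting material
9 | methyl 5-[2,4-bis(benzyloxy)phenyl]-6-methoxy-4,6-bis(trimethylsilyloxy)cyclohexa-1,4-diene-1-carboxylate (racemic ketal cycloadduct; not isolated) | COC(=O)C1=CCC(O[Si](C)(C)C)=C(c2ccc(OCc3ccccc3)cc2OCc2ccccc2)C1(OC)O[Si](C)(C)C | intermediate
10 | methyl 3-[2,4-bis(benzyloxy)phenyl]-2,4-bis(trimethylsilyloxy)benzoate (not isolated) | COC(=O)c1ccc(O[Si](C)(C)C)c(-c2ccc(OCc3ccccc3)cc2OCc2ccccc2)c1O[Si](C)(C)C | intermediate
11 | methyl 3-[2,4-bis(benzyloxy)phenyl]-2,4-dihydroxybenzoate | COC(=O)c1ccc(O)c(-c2ccc(OCc3ccccc3)cc2OCc2ccccc2)c1O | intermediate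
12 | methyl 3-[2,4-bis(benzyloxy)phenyl]-2-hydroxy-4-methoxybenzoate | COC(=O)c1ccc(OC)c(-c2ccc(OCc3ccccc3)cc2OCc2ccccc2)c1O | intermediate
13 | 2-[2,4-bis(benzyloxy)phenyl]-6-(hydroxymethyl)-3-methoxyphenol | OCc1ccc(OC)c(-c2ccc(OCc3ccccc3)cc2OCc2ccccc2)c1O | intermediate
14 | 3-[2,4-bis(benzyloxy)phenyl]-2-hydroxy-4-methoxybenzaldehyde | O=Cc1ccc(OC)c(-c2ccc(OCc3ccccc3)cc2OCc2ccccc2)c1O | intermediate
15 | 3-(2,4-dihydroxyphenyl)-2-hydroxy-4-methoxybenzaldehyde | O=Cc1ccc(OC)c(-c2ccc(O)cc2O)c1O | intermediate
16 | 5-(3-formyl-2-hydroxy-6-methoxyphenyl)-2,4-dihydroxybenzaldehyde | O=Cc1ccc(OC)c(-c2cc(C=O)c(O)cc2O)c1O | intermediate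
17 | ethyl (triphenylphosphoranylidene)acetate | CCOC(=O)C=P(c1ccccc1)(c1ccccc1)c1ccccc1 | starting material
18 | ethyl 3-{5-[3-(3-ethoxy-3-oxoprop-1-en-1-yl)-2-hydroxy-6-methoxyphenyl]-2,4-dihydroxyphenyl}prop-2-enoate (E/Z not controlled; not isolated) | CCOC(=O)C=Cc1ccc(OC)c(-c2cc(C=CC(=O)OCC)c(O)cc2O)c1O | intermediate
19 | 7-hydroxy-6-(7-methoxy-2-oxo-2H-chromen-8-yl)-2H-chromen-2-one | COc1ccc2ccc(=O)oc2c1-c1cc2ccc(=O)oc2cc1O | intermediate
20 | tert-butyl bromoacetate | CC(C)(C)OC(=O)CBr | starting material
21 | tert-butyl {[6-(7-methoxy-2-oxo-2H-chromen-8-yl)-2-oxo-2H-chromen-7-yl]oxy}acetate | COc1ccc2ccc(=O)oc2c1-c1cc2ccc(=O)oc2cc1OCC(=O)OC(C)(C)C | intermediate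
22 | {[6-(7-methoxy-2-oxo-2H-chromen-8-yl)-2-oxo-2H-chromen-7-yl]oxy}acetic acid | COc1ccc2ccc(=O)oc2c1-c1cc2ccc(=O)oc2cc1OCC(=O)O | intermediate
23 | 2-hydroxy-4-methoxybenzaldehyde | COc1ccc(C=O)c(O)c1 | starting material
24 | 7-methoxy-3-{[6-(7-methoxy-2-oxo-2H-chromen-8-yl)-2-oxo-2H-chromen-7-yl]oxy}-2H-chromen-2-one | COc1ccc2ccc(=O)oc2c1-c1cc2ccc(=O)oc2cc1Oc1cc2ccc(OC)cc2oc1=O | intermediate
25 | 7-hydroxy-3-{[6-(7-hydroxy-2-oxo-2H-chromen-8-yl)-2-oxo-2H-chromen-7-yl]oxy}-2H-chromen-2-one (CNP0215289.0) | O=c1ccc2cc(-c3c(O)ccc4ccc(=O)oc34)c(Oc3cc4ccc(O)cc4oc3=O)cc2o1 | target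

**Count and risks**

Total step count: 16. Longest linear sequence: 16 steps (1 → 25); compounds 4, 8, 17, 20 and 23 are bought.

Steps most likely to fail, each with a fallback built on known chemistry:

Step 6. Protodesilylation or silyl migration of the crowded diene may outrun the cycloaddition, or the reaction may stop after the first C–C bond at an open-chain enoate that cannot ring-close. The fallback sets out from 3 and comes back at 11; it builds ring B by an ionic Michael–Dieckmann annulation and a separate dehydrogenation instead of a cycloaddition. Crossed Claisen condensation of 3 with excess LiCH2CO2Me (THF, −78 °C) should give methyl 4-[2,4-bis(benzyloxy)phenyl]-3-oxobutanoate F1. With NaOMe in MeOH and methyl acrylate, Michael addition at C2 gives dimethyl 2-{[2,4-bis(benzyloxy)phenyl]acetyl}pentanedioate F2 (not isolated). At reflux F2 closes by Dieckmann attack of its benzylic carbon on the distal ester to methyl 3-[2,4-bis(benzyloxy)phenyl]-2,4-dioxocyclohexane-1-carboxylate F3, as in the classical dihydroresorcylate synthesis. DDQ in dioxane at reflux then dehydrogenates F3 to 11.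

Step 5. The amide base may attack the enol silicon, the dienolate may be silylated on carbon, or the labile enol silyl ether may be lost on handling, so that the bis(silyloxy)diene is not obtained clean. The fallback sets out from 5 and comes back at 12; it uses a Brassard-type diene with a robust methyl enol ether in place of the C3 silyl ether. O-Methylation of 5 (Me2SO4, K2CO3, DMF) should give methyl 2-[2,4-bis(benzyloxy)phenyl]-3-methoxybut-2-enoate F4. γ-Deprotonation and O-silylation (LiN(iPr)2, Me3SiCl, THF, −78 °C) give 2-[2,4-bis(benzyloxy)phenyl]-1,3-dimethoxy-1-(trimethylsilyloxy)buta-1,3-diene F5. Cycloaddition with 8 under the conditions of step 6 passes through methyl 5-[2,4-bis(benzyloxy)phenyl]-4,6-dimethoxy-6-(trimethylsilyloxy)cyclohexa-1,4-diene-1-carboxylate F6 and, after loss of methanol, methyl 3-[2,4-bis(benzyloxy)phenyl]-4-methoxy-2-(trimethylsilyloxy)benzoate F7. Acidic work-up then gives 12 directly, so step 7 is no longer needed.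

Step 11. The electrophilic formylation of the tris-phenol may show poor site selectivity (attack between the two hydroxyls of the resorcinol ring, or on ring B para to its hydroxyl), or O-formylation and over-formylation may intervene. The fallback sets out from 14 and comes back at 19; it makes the ring A pyranone by von Pechmann annulation, which needs a free phenol next to the reacting C–H and so cannot touch ring B once that is a coumarin. Compound 14 with 17 in refluxing PhNEt2 should give, through ethyl 3-{3-[2,4-bis(benzyloxy)phenyl]-2-hydroxy-4-methoxyphenyl}prop-2-enoate F8 (not isolated), 8-[2,4-bis(benzyloxy)phenyl]-7-methoxy-2H-chromen-2-one F9. BCl3 and pentamethylbenzene (CH2Cl2, −78 °C) then give 8-(2,4-dihydroxyphenyl)-7-methoxy-2H-chromen-2-one F10. Malic acid in conc. H2SO4 at about 110 °C annulates ring A para to the hydroxyl next to the biaryl bond and gives 19.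

**Further compounds**

F1 | step 6 | methyl 4-[2,4-bis(benzyloxy)phenyl]-3-oxobutanoate | COC(=O)CC(=O)Cc1ccc(OCc2ccccc2)cc1OCc1ccccc1
F2 | step 6 | dimethyl 2-{[2,4-bis(benzyloxy)phenyl]acetyl}pentanedioate | COC(=O)CCC(C(=O)OC)C(=O)Cc1ccc(OCc2ccccc2)cc1OCc1ccccc1
F3 | step 6 | methyl 3-[2,4-bis(benzyloxy)phenyl]-2,4-dioxocyclohexane-1-carboxylate | COC(=O)C1CCC(=O)C(c2ccc(OCc3ccccc3)cc2OCc2ccccc2)C1=O
F4 | step 5 | methyl 2-[2,4-bis(benzyloxy)phenyl]-3-methoxybut-2-enoate | COC(=O)C(=C(C)OC)c1ccc(OCc2ccccc2)cc1OCc1ccccc1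
F5 | step 5 | 2-[2,4-bis(benzyloxy)phenyl]-1,3-dimethoxy-1-(trimethylsilyloxy)buta-1,3-diene | COC(O[Si](C)(C)C)=C(c1ccc(OCc2ccccc2)cc1OCc1ccccc1)C(=C)OC
F6 | step 5 | methyl 5-[2,4-bis(benzyloxy)phenyl]-4,6-dimethoxy-6-(trimethylsilyloxy)cyclohexa-1,4-diene-1-carboxylate | COC(=O)C1=CCC(OC)=C(c2ccc(OCc3ccccc3)cc2OCc2ccccc2)C1(OC)O[Si](C)(C)C
F7 | step 5 | methyl 3-[2,4-bis(benzyloxy)phenyl]-4-methoxy-2-(trimethylsilyloxy)benzoate | COC(=O)c1ccc(OC)c(-c2ccc(OCc3ccccc3)cc2OCc2ccccc2)c1O[Si](C)(C)C
F8 | step 11 | ethyl 3-{3-[2,4-bis(benzyloxy)phenyl]-2-hydroxy-4-methoxyphenyl}prop-2-enoate | CCOC(=O)C=Cc1ccc(OC)c(-c2ccc(OCc3ccccc3)cc2OCc2ccccc2)c1O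
F9 | step 11 | 8-[2,4-bis(benzyloxy)phenyl]-7-methoxy-2H-chromen-2-one | COc1ccc2ccc(=O)oc2c1-c1ccc(OCc2ccccc2)cc1OCc1ccccc1
F10 | step 11 | 8-(2,4-dihydroxyphenyl)-7-methoxy-2H-chromen-2-one | COc1ccc2ccc(=O)oc2c1-c1ccc(O)cc1O
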